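## Structural features

The target 18 is the ester of octadecan-1-ol, an unbranched C18 primary alcohol, with 3-(2,4-dihydroxy-3-methoxyphenyl)propanoic acid. Its only ring is a benzene ring, joined through C1 to the CH2CH2C(=O)O chain. The ring is substituted on four neighbouring carbons, C1 (chain), C2 (hydroxyl), C3 (methoxyl) and C4 (hydroxyl), whereas C5 and C6 carry hydrogen. There is no stereocentre, so no stereocentres stand next to each other and no configuration has to be set; the only stereochemical elements met on the way are transient alkene geometries. Two features are fragile: the electron-rich 2-methoxyresorcinol nucleus, open to oxidation and to electrophilic attack at C5, and the C2 hydroxyl, which can attack the ester carbonyl and close a six-membered lactone (a chroman-2-one) with expulsion of the C18 alcohol under acid, base or heat. The real difficulty is the oxygen pattern, not the chain: a methoxyl flanked by two free hydroxyls on contiguous carbons next to a carbon substituent is not reached cleanly by selective methylation or electrophilic substitution of a simpler phenol. The key step exploits the fact that C2, C3 and C4 with their oxygens correspond to the ester carbon, the alpha carbon and the ketone carbon of a 2-methoxyacetoacetate, that C5 is its methyl carbon, and that C6, C1 and the first chain carbon form a prop-2-ynoate unit. Because C5 and C6 are bare, a terminal alkyne suffices and the ring can be assembled from a four-carbon diene and a two-carbon dienophile.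

## Logic of the disconnections

**18 to 17.** The two phenolic O–H bonds are traced back to O–benzyl bonds and the Cα–Cβ single bond to a double bond. The cut is placed here because the free C2 hydroxyl of 18 can lactonise onto the ester, so the phenols are uncovered last and under neutral conditions; one hydrogenation then does three jobs. The gain is that every compound before the last step is non-phenolic and robust. The demand on the forward step is complete hydrogenolysis of the hindered C2 ether at ambient temperature without acid or base.

**17 to 10 and 15.** The Cα=Cβ double bond is cut (carbonyl olefination), with 16 as the transient partner of 15. This is the one chain bond that divides the molecule into an arene carrying a single carbon and a fragment that already holds the complete C18 ester, so no esterification is ever run on a phenolic substrate. The gain is two fragments of similar size made independently. The demand is an olefination that tolerates an electron-rich, ortho-substituted aldehyde; its geometry is irrelevant.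

**15 to 13 to 11 and 12.** The C–P bond and the ester C–O bond are cut. The long alcohol thus enters in the first step of the branch by a plain acid-catalysed esterification, without an acyl halide. The gain is that both components are bulk chemicals. The demand is that quaternisation and ylide formation spare the ester.

**10 to 9 to 8.** The benzylic CH2–OH is taken back to the ester carbonyl, and the two O–benzyl bonds are cut. The ring-forming step delivers C1 at the ester oxidation level with both phenols free, and benzyl is chosen because its removal costs no extra step. The gain is arrival at the product of the key step. The demand is alkylation of both phenols, including the hydrogen-bonded and flanked C2 hydroxyl, and a hydride reduction that leaves the ethers alone.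

**8 to 5 and 6.** The ring bonds C1–C2 and C5–C6 are cut, through 7. This divides the ring into a C4 piece that carries all three oxygens at the correct oxidation level and a C2 piece that carries the one-carbon handle. Aromaticity then arises by elimination of the ketal methoxyl, with no oxidant. The gain is the largest of the route: the tetrasubstituted arene is reduced to two acyclic components, and the methoxyl/hydroxyl differentiation is built in. The demand is a regioselective union (CH2 terminus to the beta carbon of the alkyne) and loss of the methoxyl, not the silyloxy group, from the ketal carbon.

**5 to 4 to 3.** Two O–Si bonds are cut, one after the other. Stepwise enolisation (first the acidic C2–H with an amine base, then the gamma C–H with a lithium amide) is the dependable way to such dienes. The gain is a simple beta-keto ester. The demand is anhydrous handling and a gamma-deprotonation that outruns attack at the ester.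

**3 to 1 and 2.** The C2–C3 bond (alpha carbon to acyl carbon) is cut, so the methoxyl is on carbon from the outset. An entry from an unsubstituted acetoacetate by diazo transfer and carbene O–H insertion was set aside: it needs a sulfonyl azide, an isolated diazo ester and a precious-metal catalyst, and takes two steps where one suffices. The gain is two cheap commercial liquids and no energetic intermediate. The demand is a crossed acylation of an ester enolate without self-condensation or double addition, which the chelated adduct formed from 2 provides.

## Other disconnections considered

**Alternative 1:** The chain is cut at the Cα–C(=O) bond and at the ester C–O bond. The dibenzyl ether of the target, octadecyl 3-[2,4-bis(benzyloxy)-3-methoxyphenyl]propanoate A3, is thereby traced back to the styrene 2,4-bis(benzyloxy)-1-ethenyl-3-methoxybenzene A1, carbon monoxide A2 and 11.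
- **Forward key step:** Pd(OAc)2 with 1,2-bis(di-tert-butylphosphinomethyl)benzene and CH3SO3H would form a cationic divalent palladium hydride. This adds to A1 with the metal at the terminal carbon, inserts A2, and is cleaved by 11 to give A3 and regenerate the hydride. No ring closes; hydrogenolysis of A3 would give 18.
- **In its favour:** it is a fully atom-economic three-component union, the bulky chelating ligand is expected to steer even a styrene to the linear ester, and 11 is used as such, with no activated C2 reagent and no phosphine oxide waste. On atom economy it is better than the chosen olefination.
- **Against it here:** it does not touch the difficult part of the molecule, since A1 must come from an arene that already has the oxygen pattern (for example from 16 by methylenation). A1 is an electron-rich styrene with an ortho alkoxy group, so Markovnikov addition of 11 and cationic oligomerisation would compete under a strong sulfonic acid, and the branched benzylic palladium alkyl is stabilised by the ring. 11 is a waxy solid that cannot serve as solvent, so the alcoholysis that closes the cycle runs at low alcohol concentration. Pressurised A2 is a toxic gas.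
- **Comparison:** structurally it replaces only steps 7 to 9 and still needs steps 1 to 6. Mechanistically it trades a predictable carbonyl olefination for a regioselectivity that rests on ligand control. In step count it is about the equal of the chosen end game (methylenation, carbonylation and hydrogenolysis from 16, against oxidation–olefination and hydrogenation plus two steps for 15). It is ranked lower because of the hazard of A2 and the acid sensitivity of A1.

**Alternative 2:** The ring is cut at C3–C4 at the oxidation level of a cyclohexane-1,3-dione. Octadecyl 3-(3-methoxy-2,4-dioxocyclohexyl)propanoate A5 is traced back to the symmetric keto diester dioctadecyl 4-(2-methoxyacetyl)heptanedioate A4.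
- **Forward key step:** KOtBu would deprotonate the methoxymethyl carbon next to the ketone of A4, and the enolate would attack either of the two equivalent ester carbonyls (a Dieckmann-type Claisen condensation). This closes the six-membered ring with loss of one molecule of 11. A dehydrogenation of A5 would then be needed to reach 18.
- **In its favour:** symmetry removes any regiochemical question in the ring closure, the chain and its C18 ester are in place from the start, and the methoxyl flanked by two oxygens arises naturally as a 2-methoxy-1,3-dione. It uses no protecting group and no organometallic reagent, and on these two points it is better than the chosen plan.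
- **Against it here:** A4 is not trivial, because two acrylate-derived arms must be placed on the methyl-side carbon of a methoxymethyl ketone, which will need an activating group and its removal. One equivalent of the heaviest building block, 11, is discarded in the key step, and alkoxide exchange can scramble the remaining ester. The ring is formed at the wrong oxidation level, so an oxidant or a hot dehydrogenation catalyst must act on a substrate that turns into an oxidation-prone resorcinol with a lactonisable ortho-hydroxy ester.
- **Comparison:** structurally both plans build the oxygenated ring from acyclic carbonyl compounds and place the methoxyl on carbon before the ring exists. Mechanistically the alternative closes the ring by Claisen condensation and then needs a separate redox step, whereas the chosen plan closes it by cycloaddition and aromatises by a redox-neutral elimination. In step count the alternative, at perhaps five or six steps, would be the shorter if the aromatisation can be made clean, and this is named as its advantage; that step, however, is judged more uncertain than any step of the chosen plan.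

**Alternative 3:** The cut is the aryl C1–Cβ bond, with the lactone 7-hydroxy-8-methoxychroman-2-one A8 as the product of the key step, made from 2-methoxybenzene-1,3-diol A6 and acrylic acid A7.
- **Forward key step:** under Amberlyst-15 or CH3SO3H, C4 of A6 would add to the beta carbon of protonated A7 (a Friedel–Crafts conjugate addition), and the neighbouring hydroxyl would be acylated, closing the six-membered lactone. Ring opening of A8 with 11 would then give 18.
- **In its favour:** two steps, no protecting group, no metal. The symmetry of A6 makes C4 and C6 equivalent, each ortho to one hydroxyl and para to the other, while C5 is meta to both, so the regiochemistry is as secure as in the chosen plan. The lactone also differentiates the two hydroxyls, and its opening reveals exactly the target. On step count and on reagent hazard this alternative is clearly the better, and on regiocontrol it is the equal.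
- **Against it here:** it buys the difficult oxygen pattern instead of making it, and A6 is a specialised starting material. A second alkylation at the still activated C6 of A8 and oligomerisation of A7 are to be expected as competing processes. The last step is an equilibrium between A8 plus 11 and 18, the very lactonisation noted as a fragility of the target. It must be driven by an excess of a waxy alcohol that is not easily removed, and the product can revert on heating or on acidic media.
- **Comparison:** structurally it starts from the intact arene, whereas the chosen plan constructs the arene. Mechanistically it is an electrophilic substitution under symmetry control, against a cycloaddition under polarity control. The chosen plan is kept because its ring-forming disconnection builds the arene from commodity acyclic materials, and because its ester bond is made before the phenol is revealed, so the lactone/hydroxy-ester equilibrium is never run deliberately.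

Key step: step 4

Remark on the chemistry: the enol ether geometries of 4 and 5, the ketal stereocentre of 7 and the alkene geometry of 17 are taken as immaterial, because each is destroyed in a later step. A check of the atom mapping of 5, 6 and 8 found these structures consistent, so no structure was corrected, and the changes made concern the access to 3 and the end game.

## Route

Step 1
Reactants: 1 methyl methoxyacetate; 2 N-methoxy-N-methylacetamide
Product: 3 methyl 2-methoxy-3-oxobutanoate (racemic)
Conditions: 1 (1.5 equiv), LiN(iPr)2 (1.5 equiv), THF, −78 °C; then 2, −78 → −20 °C; dilute aq. HCl, 0 °C
Reagents that add atoms: none
Why: Crossed Claisen-type acylation of a lithium ester enolate by a Weinreb amide; the chelated tetrahedral adduct should persist until the acidic quench, so the beta-keto ester is released only then and can neither add a second enolate nor protonate the first.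

Step 2
Reactants: 3 methyl 2-methoxy-3-oxobutanoate
Product: 4 methyl 2-methoxy-3-(trimethylsilyloxy)but-2-enoate (E/Z mixture)
Conditions: Me3SiCl, Et3N, toluene, 20 °C; filtration, distillation
Reagents that add atoms: chlorotrimethylsilane, C[Si](C)(C)Cl
Why: Soft enolisation: amine base and silyl chloride O-silylate the enol of the beta-keto ester to give the conjugated silyl enol ether; the geometry is irrelevant because both isomers lead to the same diene.

Step 3
Reactants: 4 methyl 2-methoxy-3-(trimethylsilyloxy)but-2-enoate
Product: 5 1,2-dimethoxy-1,3-bis(trimethylsilyloxy)buta-1,3-diene
Conditions: LiN(iPr)2, THF, −78 °C; then Me3SiCl, −78 → 0 °C; hexane, filtration under argon, used crude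
Reagents that add atoms: chlorotrimethylsilane, C[Si](C)(C)Cl
Why: Kinetic gamma-deprotonation of the vinylogous ester by the lithium amide gives a dienolate that is O-silylated at the ester oxygen, the standard second stage in the preparation of 1,3-bis(silyloxy)dienes; the existing silyl enol ether blocks the alpha position.

Step 4
Reactants: 5 1,2-dimethoxy-1,3-bis(trimethylsilyloxy)buta-1,3-diene; 6 methyl propiolate
Product: 8 methyl 2,4-dihydroxy-3-methoxybenzoate, via silylated cyclohexadiene cycloadduct 7 (not isolated)
Conditions: 6 (1.2 equiv), toluene, 0 → 60 °C; then dilute aq. HCl, THF, 20 °C
Reagents that add atoms: none
Why: The CH2 terminus of 5, the carbon with the largest HOMO coefficient, should bond to the beta carbon of 6 while the ketene-acetal carbon bonds to the alpha carbon, in a strongly asynchronous [4+2] cycloaddition that can equally be read as a Mukaiyama–Michael addition followed by closure of the allenoate onto the dioxygenated cation (a Michael–Claisen sequence); both readings lead to the same 1,4-cyclohexadiene 7. The closest known reaction type is the Diels–Alder reaction of 1-alkoxy-1,3-bis(silyloxy)buta-1,3-dienes and related 1-methoxy-3-silyloxy dienes with acetylenic esters, which delivers hydroxybenzoates after loss of the C1 alkoxy group. The single ring is closed by intermolecular [4+2] cycloaddition, forming C1–C2 and C5–C6 of the future arene, and it is aromatised by elimination, with no oxidant. On acidic work-up the two O–Si bonds should be hydrolysed, the mixed ketal carbon (arene C2) should collapse to a carbonyl with loss of methanol, and the resulting cyclohexenedione should enolise to the resorcinol 8. No stereocentre survives: the ketal carbon of 7 is formed racemic and becomes sp2. The step needs regioselectivity (ester next to one hydroxyl and para to the other, C5 and C6 bare), which is secured by the matched polarisation of the nucleophilic CH2 terminus and the electrophilic beta carbon of the ynoate. It also needs loss of the methoxyl and not of the silyloxy group from the ketal carbon, which is secured by cleaving the O–Si bond first in aqueous acid so that this oxygen stays on the ring as the C2 hydroxyl. The methoxyl on the central diene carbon sits on an sp2 carbon throughout and is carried unchanged to C3.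

Step 5
Reactants: 8 methyl 2,4-dihydroxy-3-methoxybenzoate
Product: 9 methyl 2,4-bis(benzyloxy)-3-methoxybenzoate
Conditions: BnBr (2.5 equiv), K2CO3, DMF, 60 °C
Reagents that add atoms: benzyl bromide, BrCc1ccccc1
Why: Williamson ether synthesis on both phenoxides; warm DMF is used because the C2 hydroxyl is hydrogen-bonded to the ester and flanked by the methoxyl, and a dipolar aprotic solvent favours O- over C-alkylation.

Step 6
Reactants: 9 methyl 2,4-bis(benzyloxy)-3-methoxybenzoate
Product: 10 [2,4-bis(benzyloxy)-3-methoxyphenyl]methanol
Conditions: iBu2AlH (2.5 equiv), CH2Cl2, −78 → 0 °C; aq. KNaC4H4O6
Reagents that add atoms: none
Why: Hydride reduction of the aryl ester to the primary benzylic alcohol; benzyl and methyl aryl ethers are inert to the aluminium hydride, and the tartrate work-up avoids acid, to which the electron-rich benzylic alcohol is sensitive.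

Step 7
Reactants: 11 octadecan-1-ol; 12 bromoacetic acid
Product: 13 octadecyl 2-bromoacetate
Conditions: TsOH·H2O (cat.), toluene, reflux, Dean–Stark trap
Reagents that add atoms: none
Why: Fischer esterification driven to completion by azeotropic removal of water; the free acid replaces an acyl bromide to avoid a corrosive lachrymator, and the primary bromide is stable to the acidic conditions.

Step 8
Reactants: 13 octadecyl 2-bromoacetate
Product: 15 octadecyl (triphenylphosphoranylidene)acetate, via phosphonium bromide 14 (not isolated)
Conditions: PPh3, toluene, 60 °C; then aq. NaOH, CH2Cl2, 0 °C
Reagents that add atoms: triphenylphosphine, c1ccc(cc1)P(c1ccccc1)c1ccccc1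
Why: SN2 quaternisation of the phosphine by the alpha-bromo ester, then deprotonation of the acidic methylene of the phosphonium salt by cold aqueous hydroxide, should give the ester-stabilised ylide (Wittig reagent) without saponification.

Step 9
Reactants: 10 [2,4-bis(benzyloxy)-3-methoxyphenyl]methanol; 15 octadecyl (triphenylphosphoranylidene)acetate
Product: 17 octadecyl (E)-3-[2,4-bis(benzyloxy)-3-methoxyphenyl]prop-2-enoate, via benzaldehyde 16 (not isolated)
Conditions: activated MnO2 (excess), 15 (1.3 equiv), toluene, 80 °C
Reagents that add atoms: none
Why: Tandem oxidation–Wittig process: MnO2 should oxidise the activated benzylic alcohol to 16, which is trapped as it forms by the stabilised ylide, itself inert to the oxidant, to give the E enoate; the alkene geometry is of no consequence because it is hydrogenated in step 10.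

Step 10
Reactants: 17 octadecyl (E)-3-[2,4-bis(benzyloxy)-3-methoxyphenyl]prop-2-enoate
Product: 18 octadecyl 3-(2,4-dihydroxy-3-methoxyphenyl)propanoate
Conditions: H2 (1 atm), Pd/C, EtOAc–THF, 20 °C
Reagents that add atoms: none
Why: Heterogeneous catalytic hydrogenation should saturate the conjugated alkene and hydrogenolyse both benzyl ethers in one operation; the neutral medium and ambient temperature leave the octadecyl ester intact and give the freed C2 hydroxyl no catalyst for lactonisation.

## Compound list

1 | methyl methoxyacetate | COCC(=O)OC | starting material
2 | N-methoxy-N-methylacetamide | CC(=O)N(C)OC | starting material
3 | methyl 2-methoxy-3-oxobutanoate (racemic) | CC(=O)C(OC)C(=O)OC | intermediate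
4 | methyl 2-methoxy-3-(trimethylsilyloxy)but-2-enoate (E/Z mixture) | CC(O[Si](C)(C)C)=C(OC)C(=O)OC | intermediate
5 | 1,2-dimethoxy-1,3-bis(trimethylsilyloxy)buta-1,3-diene (geometry immaterial) | C=C(O[Si](C)(C)C)C(OC)=C(OC)O[Si](C)(C)C | intermediate
6 | methyl propiolate (methyl prop-2-ynoate) | C#CC(=O)OC | starting material
7 | methyl 5,6-dimethoxy-4,6-bis(trimethylsilyloxy)cyclohexa-1,4-diene-1-carboxylate (racemic; not isolated) | COC(=O)C1=CCC(O[Si](C)(C)C)=C(OC)C1(OC)O[Si](C)(C)C | intermediate
8 | methyl 2,4-dihydroxy-3-methoxybenzoate | COC(=O)c1ccc(O)c(OC)c1O | intermediate
9 | methyl 2,4-bis(benzyloxy)-3-methoxybenzoate | COC(=O)c1ccc(OCc2ccccc2)c(OC)c1OCc1ccccc1 | intermediate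
10 | [2,4-bis(benzyloxy)-3-methoxyphenyl]methanol | OCc1ccc(OCc2ccccc2)c(OC)c1OCc1ccccc1 | intermediate
11 | octadecan-1-ol | CCCCCCCCCCCCCCCCCCO | starting material
12 | bromoacetic acid | OC(=O)CBr | starting material
13 | octadecyl 2-bromoacetate | CCCCCCCCCCCCCCCCCCOC(=O)CBr | intermediate
14 | [2-(octadecyloxy)-2-oxoethyl]triphenylphosphonium bromide (not isolated) | CCCCCCCCCCCCCCCCCCOC(=O)C[P+](c1ccccc1)(c1ccccc1)c1ccccc1.[Br-] | intermediate
15 | octadecyl (triphenylphosphoranylidene)acetate | CCCCCCCCCCCCCCCCCCOC(=O)C=P(c1ccccc1)(c1ccccc1)c1ccccc1 | intermediate
16 | 2,4-bis(benzyloxy)-3-methoxybenzaldehyde (not isolated) | O=Cc1ccc(OCc2ccccc2)c(OC)c1OCc1ccccc1 | intermediate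
17 | octadecyl (E)-3-[2,4-bis(benzyloxy)-3-methoxyphenyl]prop-2-enoate | CCCCCCCCCCCCCCCCCCOC(=O)/C=C/c1ccc(OCc2ccccc2)c(OC)c1OCc1ccccc1 | intermediate
18 | octadecyl 3-(2,4-dihydroxy-3-methoxyphenyl)propanoate | CCCCCCCCCCCCCCCCCCOC(=O)CCc1ccc(O)c(OC)c1O | target

## Step count and least certain steps

Total step count: 10. Longest linear sequence: 8 steps (steps 1, 2, 3, 4, 5, 6, 9 and 10); steps 7 and 8 form a two-step branch that joins at step 9.

**Step 4 (key step).**
- Risk: the cycloaddition may be slow, because the ketene-acetal terminus of 5 is fully substituted and one of its oxygen substituents must point into the diene in the reactive s-cis conformer. Over a long reaction time, silyl migration and hydrolysis of the diene and oligomerisation of the ynoate would consume the partners, and the conjugate addition might stop before ring closure. A second risk is aromatisation by loss of the silyloxy group instead of the methoxyl, which would leave the C2 oxygen methylated.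
- Fallback: from 5, the same two ring bonds are formed one after the other by polar chemistry. Me3SiOTf-catalysed addition of the CH2 terminus of 5 to the oxocarbenium ion generated from methyl 3,3-dimethoxypropanoate (a bench-stable acetal of formylacetate; CH2Cl2, −78 °C) would give, after aqueous work-up, dimethyl 2,5-dimethoxy-3-oxoheptanedioate F1. NaOMe in methanol should then bring about Dieckmann closure of the C6 carbanion onto the C1 ester, beta-elimination of the C5 methoxyl and enolisation, coming back to the route at 8.

**Step 3.**
- Risk: gamma-deprotonation may be incomplete or accompanied by attack of the amide at the ester and by C-silylation. The bis(trimethylsilyl) diene may also be lost by hydrolysis or silyl migration during isolation, because it cannot be chromatographed.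
- Fallback: from 3, without passing through 4, double soft enolisation with Et3SiOTf and Et3N (Et2O, 0 °C) in one flask would give 1,2-dimethoxy-1,3-bis(triethylsilyloxy)buta-1,3-diene F2, which is expected to tolerate handling and storage much better. Its reaction with 6 under the conditions of step 4 would pass through methyl 5,6-dimethoxy-4,6-bis(triethylsilyloxy)cyclohexa-1,4-diene-1-carboxylate F3 and, on acidic work-up, come back to the route at 8.

**Step 1.**
- Risk: self-condensation of the enolate of 1 on warming, and proton transfer from the acetyl group of 2 to the enolate, which would return both partners unchanged.
- Fallback: from 1, aldol addition of its lithium enolate to acetaldehyde (THF, −78 °C) would give methyl 3-hydroxy-2-methoxybutanoate F4 as a mixture of diastereomers. An aldehyde is attacked much faster than it is enolised, so proton transfer should not compete. Parikh–Doering oxidation (SO3·pyridine, DMSO, Et3N) of the secondary alcohol would then come back to the route at 3.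

**Step 9.**
- Risk: olefination of the electron-rich, ortho-substituted aldehyde 16 may be slow, so that the ylide is degraded on the oxidant surface over time, or the oxidation may stall as the MnO2 is deactivated by adsorbed material.
- Fallback: from 10, oxidation with MnO2 alone and isolation of 16, followed by a Horner–Wadsworth–Emmons reaction with the more nucleophilic phosphonate anion (LiCl, DBU, MeCN) of octadecyl 2-(diethoxyphosphoryl)acetate F5. F5 would be prepared in one step from 11 and diethylphosphonoacetic acid by carbodiimide coupling. The sequence comes back to the route at 17.

## Further compounds

F1 | step 4 | dimethyl 2,5-dimethoxy-3-oxoheptanedioate (mixture of diastereomers) | COC(=O)C(OC)C(=O)CC(OC)CC(=O)OC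
F2 | step 3 | 1,2-dimethoxy-1,3-bis(triethylsilyloxy)buta-1,3-diene | C=C(O[Si](CC)(CC)CC)C(OC)=C(OC)O[Si](CC)(CC)CC
F3 | step 3 | methyl 5,6-dimethoxy-4,6-bis(triethylsilyloxy)cyclohexa-1,4-diene-1-carboxylate (racemic) | COC(=O)C1=CCC(O[Si](CC)(CC)CC)=C(OC)C1(OC)O[Si](CC)(CC)CC
F4 | step 1 | methyl 3-hydroxy-2-methoxybutanoate (mixture of diastereomers) | CC(O)C(OC)C(=O)OC
F5 | step 9 | octadecyl 2-(diethoxyphosphoryl)acetate | CCCCCCCCCCCCCCCCCCOC(=O)CP(=O)(OCC)OCC
A1 | alternative 1 | 2,4-bis(benzyloxy)-1-ethenyl-3-methoxybenzene | C=Cc1ccc(OCc2ccccc2)c(OC)c1OCc1ccccc1
A2 | alternative 1 | carbon monoxide | [C-]#[O+]
A3 | alternative 1 | octadecyl 3-[2,4-bis(benzyloxy)-3-methoxyphenyl]propanoate | CCCCCCCCCCCCCCCCCCOC(=O)CCc1ccc(OCc2ccccc2)c(OC)c1OCc1ccccc1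
A4 | alternative 2 | dioctadecyl 4-(2-methoxyacetyl)heptanedioate | CCCCCCCCCCCCCCCCCCOC(=O)CCC(CCC(=O)OCCCCCCCCCCCCCCCCCC)C(=O)COC
A5 | alternative 2 | octadecyl 3-(3-methoxy-2,4-dioxocyclohexyl)propanoate (configuration immaterial) | CCCCCCCCCCCCCCCCCCOC(=O)CCC1CCC(=O)C(OC)C1=O
A6 | alternative 3 | 2-methoxybenzene-1,3-diol | COc1c(O)cccc1O
A7 | alternative 3 | acrylic acid | C=CC(=O)O
A8 | alternative 3 | 7-hydroxy-8-methoxychroman-2-one | COc1c(O)ccc2CCC(=O)Oc12
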